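In a one-step world I would have read the target as an end point, a product released for good. Friday's run forbade that: its target fell from 36.7 % at 3.00 h to 15.0 % at 15.0 h.

common to all: starting material 42 mM
- Sunday's: coupling partner 0.74 equiv; protic impurity 8.4 mM; temperature 20 °C; run made earlier
- Friday's: coupling partner 1.7 equiv; protic impurity 8.4 mM; temperature 50 °C; run made earlier
- Monday's: coupling partner 1.1 equiv; protic impurity 17 mM; temperature 20 °C; run made earlier
- grey: coupling partner 1.10 equiv; protic impurity 8.40 mM; temperature 75 °C; time 6.0 h
- ochre: coupling partner 1.10 equiv; protic impurity 8.40 mM; temperature 50 °C; time 6.0 h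
- blue: coupling partner 1.10 equiv; protic impurity 8.40 mM; temperature 25 °C; time 6.0 h

| run | time / h | target / % |
|---|---|---|
| Sunday's | 5.00 | 2.9 |
| Sunday's | 15.0 | 6.9 |
| Sunday's | 25.0 | 16.3 |
| Sunday's | 40.0 | 24.0 |
| Sunday's | 60.0 | 32.8 |
| Sunday's | 72.0 | 35.8 |
| Friday's | 1.33 | 23.9 |
| Friday's | 2.50 | 34.6 |
| Friday's | 3.00 | 36.7 |
| Friday's | 6.00 | 30.4 |
| Friday's | 10.0 | 21.0 |
| Friday's | 15.0 | 15.0 |
| Monday's | 6.00 | 4.0 |
| Monday's | 10.0 | 7.8 |
| Monday's | 20.0 | 14.6 |
| Monday's | 40.0 | 25.1 |
| Monday's | 72.0 | 36.1 |

(each reading ± 1 percentage point)



- the flask that comes out highest in amount of target, in percent of the starting material charged, or "all alike" when all lie within 1.5 percentage points (grey / ochre / blue / all alike)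
- target at the end, in percent of the starting material charged, grey
- target at the end, in percent of the starting material charged, ochre
- target at the end, in percent of the starting material charged, blue

I ran the flask in slow motion on two assumptions of my own, which the readings allow but do not prove: the protic impurity removes starting material one for one, and the target is lost by taking up a second coupling partner.

From the first instants the impurity competes with the coupling for the starting material, and on my assumption its charge can take at most 20.0 % of the starting material in grey, ochre and blue, whose charges are the same. The rest, which I call the open share, stays available for coupling.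

In the middle the target builds, and each target made costs one partner.

At the end, with the feed over, d[target]/dt = d[partner]/dt = −k[partner][target], so [target] − [partner] stays constant. The integrated law then makes ln([target]/[partner]) linear in time. The target levels off at that difference if it is positive, the partner being the limiting reagent of this second step, and tends to zero if it is negative.

I call this difference the partner floor. Once the impurity charge is spent, it is twice the open share minus the partner equivalents, 50.0 % for these flasks. Each percent of starting material left uncoupled lowers it by two. Friday's recipe gives −10.0 %, a negative floor, which fits its falling readings. I did not expect blue, at 25 °C, to come near the floor by 6.0 h, since Monday's run read 4.0 % at 6.00 h.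

The forecast put ochre highest, with grey 25 %, ochre 33 % and blue 10 %, and said of grey “much lower if target self-consumes”. My floor stood above its grey figure.

    coupling partner + target → over-reaction product (k = 1.84 L mol⁻¹ h⁻¹, Ea = 56.0 kJ mol⁻¹)
    starting material + protic impurity → quenched substrate (k = 4.87 L mol⁻¹ h⁻¹, Ea = 75.0 kJ mol⁻¹)
    coupling partner + intermediate D ⇌ intermediate E (K = 18.4 L mol⁻¹, k = 1.44 L mol⁻¹ h⁻¹, Ea = 79.0 kJ mol⁻¹, ΔH = −60.0 kJ mol⁻¹)
    coupling partner ⇌ dormant form (K = 0.390, k = 0.265 h⁻¹, Ea = 93.0 kJ mol⁻¹, ΔH = −60.0 kJ mol⁻¹)
    starting material + coupling partner ⇌ intermediate A (K = 9.50 L mol⁻¹, k = 7.10 L mol⁻¹ h⁻¹, Ea = 68.0 kJ mol⁻¹, ΔH = −25.0 kJ mol⁻¹)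
    intermediate C → target (k = 0.0519 h⁻¹, Ea = 100 kJ mol⁻¹)
    intermediate D → intermediate C (k = 0.178 h⁻¹, Ea = 87.0 kJ mol⁻¹)
    starting material + coupling partner → intermediate C (k = 8.20 L mol⁻¹ h⁻¹, Ea = 48.0 kJ mol⁻¹)
    coupling partner + intermediate B → intermediate D (k = 0.641 L mol⁻¹ h⁻¹, Ea = 54.0 kJ mol⁻¹)
    starting material ⇌ intermediate B (K = 2.00, k = 0.316 h⁻¹, Ea = 103 kJ mol⁻¹, ΔH = 4.00 kJ mol⁻¹)
    (constants at 25 °C)

The flasks gave ochre highest: ochre 39.1 %, grey 26.7 %, blue 7.42 %, with ochre 6.1 percentage points above the forecast. At 6.00 h ochre still held 14.5 % of its partner charge, against 0.379 % in grey. The floor, less twice the starting material and intermediate B standing there, gives 26.1 % for grey, which read 26.7 %. For ochre left until 60.0 h the same reckoning gives 34.5 %, and ochre then held 34.9 %.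

Readings and results were generated by integration on assumed constants; noise was put on by code.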